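The data stem from a simulated flask on assumed constants; the scatter is artificial.

Time comes first: Friday's Ja reads 11% at 2.00 d and 11% at 3.00 d, and Saturday's ends at 19%, so we expect maple and oak to be moving slowly by 6.0 d, twice the time of those last readings. What matters is where they stop.

all flasks: Ja 0.10 M
- Saturday's: Jc 1.8 equiv; Jb 1.2 equiv; run made earlier
- Friday's: Jc 3.4 equiv; Jb 1.2 equiv; run made earlier
- maple: Jc 3.00 equiv; Jb 1.20 equiv; time 6.0 d
- oak: Jc 3.90 equiv; Jb 1.20 equiv; time 6.0 d

| run | time / d | Ja / % | Jf / % |
|---|---|---|---|
| Saturday's | 0.250 | 62 | 35 |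
| Saturday's | 0.417 | 50 | 44 |
| Saturday's | 0.833 | 34 | 59 |
| Saturday's | 1.67 | 22 | 64 |
| Saturday's | 3.00 | 19 | 63 |
| Friday's | 0.250 | 58 | 36 |
| Friday's | 0.833 | 30 | 62 |
| Friday's | 1.25 | 21 | 65 |
| Friday's | 2.00 | 11 | 65 |
| Friday's | 3.00 | 11 | 65 |

(each reading ± 1.5 percentage points)

1. part of the Ja that has reacted at the end, maple
2. part of the Ja that has reacted at the end, oak
3. what raising the equivalents of Jc from its lowest to its highest value here does to the part of the Ja that has reacted (changes below 5 percentage points count as none) (it rises / it falls / no change)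



The bench rule says more base gives more conversion. Between the two runs Ja left fell by 8 percentage points, and that slope adds 4.5 points from maple to oak. A slope like this assumes that Jc stays short, so we count instead.

Suppose each reacted Ja and each point of Ja missing from Ja plus Jf spends one Jb. Friday's has then spent 1.13 equiv of its 1.2 equiv. Putting that answer back in, the remainder splits evenly between the two drains, so conversion tops out near 92.5%. Suppose also that each Jb spent and each Ja reacted takes one Jc. The Jc need, Jb charged plus that ceiling, is 2.12 equiv.

Saturday's count at its last reading is 1.80 equiv, level with its charge, so we read Jc there as the limiting reagent. Charge over need is 1.41 for maple and 1.84 for oak, both above one, so we expect both flasks near the ceiling, with no change.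

The forecast gives 88% (85% to 90%) for maple and 90% (87% to 93%) for oak, and says it rises: “This looks like an equilibrium that the base pulls forward”. We part from it on the trend.

Maple gives 91.0% and oak 91.1%, a change of 0.12 points: no change. Free Jc at the end of maple is 29.8% of its charge, and the need leaves 29.2%.

    Ja + Jd → Je + Jf (k = 2.76 × 10⁻⁴ L mol⁻¹ s⁻¹)
    Jd + Je ⇌ Jb, settled at all times (K = 2030 L mol⁻¹)
    Je + Jc ⇌ Jg, settled at all times (K = 31700 L mol⁻¹)
    Jd + Jf → Jh (k = 6.07 × 10⁻⁵ L mol⁻¹ s⁻¹)

In a neighbour of maple with 3.00 equiv of Jb, the ceiling passes the whole Ja, so the need is 4.00 equiv, above the 3.00 equiv of Jc, and Jb should stop at 33.3% of its charge. The flask gives 99.9% reacted, Jc at 1.5% and Jb at 34.1%.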